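**Strategy.** Ring B (numbered as the quinone: C-1 and C-4 carbonyl, C-2 and C-3 methoxy, C-5 bearing ring C, C-6 H) is built as a carbocycle from two three-carbon pieces. At the resorcinol level its oxygenated carbons C-2 to C-4 are a 1,3-dimethoxyacetone unit, so the ring is cut at C-1–C-2 and C-4–C-5 into methyl 2,4-dimethoxyacetoacetate and an alkynoate carrying the chromene. One base-mediated operation joins them: Michael addition (C-4 to C-5), Claisen closure (C-2 to C-1) and loss of the blocking ester give a 2,4-dimethoxyresorcinol. Asymmetric hydrogenation then sets C-3 of the chroman; phenol-directed oxidation and acidic methanolysis deliver the dimethoxyquinone.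

Key step: step 8

Remark: it is assumed that the antipode of the phosphine–oxazoline ligand that gives the (3S) centre in step 9 is found by testing both commercially available antipodes.

**Route**

Step 1
Reactants: 1 2-hydroxy-3,4-dimethoxybenzaldehyde
Product: 2 3,4-dimethoxy-2-(methoxymethoxy)benzaldehyde
Conditions: MOMCl, i-Pr2NEt, CH2Cl2, 0 °C to rt
Reagents that add atoms: chloromethyl methyl ether (MOMCl), COCCl
Why: Williamson-type O-alkylation of the phenol masks the oxygen that becomes the C-8 hydroxyl with an acetal that should survive base, organolithium and PhI(OAc)2 and falls off in the last step.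

Step 2
Reactants: 2 3,4-dimethoxy-2-(methoxymethoxy)benzaldehyde
Product: 4 3,4-dimethoxy-2-(methoxymethoxy)phenol, via aryl formate 3 (not isolated)
Conditions: mCPBA, NaHCO3, CH2Cl2, 0 °C to rt; then K2CO3, MeOH, rt
Reagents that add atoms: 3-chloroperbenzoic acid (mCPBA), O=C(OO)c1cccc(Cl)c1
Why: Baeyer–Villiger (Dakin-type) oxidation, in which the electron-rich aryl group migrates to oxygen, followed by methanolysis of formate 3, turns the formyl-bearing carbon into the phenol that becomes O-1 of the chroman.

Step 3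
Reactants: 4 3,4-dimethoxy-2-(methoxymethoxy)phenol
Product: 5 2-hydroxy-4,5-dimethoxy-3-(methoxymethoxy)benzaldehyde
Conditions: MgCl2, Et3N, (CH2O)n, MeCN, reflux
Reagents that add atoms: paraformaldehyde (formaldehyde), C=O
Why: Magnesium phenoxide-directed ortho-formylation (Casnati–Skattebøl) can only take place at the single free ortho position and should give the salicylaldehyde.

Step 4
Reactants: 5 2-hydroxy-4,5-dimethoxy-3-(methoxymethoxy)benzaldehyde; 6 acrolein
Product: 7 6,7-dimethoxy-8-(methoxymethoxy)-2H-chromene-3-carbaldehyde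
Conditions: K2CO3, 1,4-dioxane, reflux
Reagents that add atoms: none
Why: Oxa-Michael addition of the phenoxide to acrolein followed by intramolecular aldol condensation, the classical 2H-chromene-3-carbaldehyde synthesis, closes ring C.

Step 5
Reactants: 7 6,7-dimethoxy-8-(methoxymethoxy)-2H-chromene-3-carbaldehyde
Product: 8 3-(2,2-dibromoethenyl)-6,7-dimethoxy-8-(methoxymethoxy)-2H-chromene
Conditions: CBr4, PPh3, Et3N, CH2Cl2, 0 °C
Reagents that add atoms: carbon tetrabromide, BrC(Br)(Br)Br
Why: Corey–Fuchs dibromo-olefination (Wittig-type reaction of Ph3P=CBr2) of the enal, buffered with Et3N to protect the acetal.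

Step 6
Reactants: 8 3-(2,2-dibromoethenyl)-6,7-dimethoxy-8-(methoxymethoxy)-2H-chromene
Product: 10 methyl 3-[6,7-dimethoxy-8-(methoxymethoxy)-2H-chromen-3-yl]prop-2-ynoate, via lithium acetylide 9 (not isolated)
Conditions: n-BuLi (2.1 equiv), THF, −78 °C; then ClCO2Me, −78 °C to rt
Reagents that add atoms: methyl chloroformate, COC(=O)Cl
Why: Second stage of the Corey–Fuchs sequence (Fritsch–Buttenberg–Wiechell rearrangement to acetylide 9) with C-acylation of the acetylide by the chloroformate.

Step 7
Reactants: 11 methyl methoxyacetate (2 equiv)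
Product: 12 methyl 2,4-dimethoxy-3-oxobutanoate (racemic)
Conditions: NaH, THF, reflux; then AcOH
Reagents that add atoms: none
Why: Claisen self-condensation of the ester, driven by deprotonation of the β-keto ester formed.

Step 8
Reactants: 10 methyl 3-[6,7-dimethoxy-8-(methoxymethoxy)-2H-chromen-3-yl]prop-2-ynoate; 12 methyl 2,4-dimethoxy-3-oxobutanoate
Product: 15 5-[6,7-dimethoxy-8-(methoxymethoxy)-2H-chromen-3-yl]-2,4-dimethoxybenzene-1,3-diol, via Michael adduct 13 (not isolated), via cyclised keto ester 14 (not isolated)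
Conditions: NaH (1.1 equiv), THF, 0 to 60 °C; then LiCl, DMSO–H2O, 110 °C; then aq. HCl to pH 4
Reagents that add atoms: none
Why: The sodium enolate of 12 adds through its doubly activated methine carbon (future C-4) to the alkyne carbon of 10 that carries the chromene (future C-5), and protonation of the allenolate anti to the new quaternary carbon should place the ester cis to it in the (Z)-acrylate 13; the only enolisable carbon left, the methoxymethylene carbon (future C-2), then attacks the acrylate ester carbon (future C-1) in a Claisen condensation to 14, after which chloride demethylates the blocking ester (Krapcho) and loss of CO2 aromatises ring B. The closest known reaction type is the one-pot Michael addition–Dieckmann/Claisen annulation of 3-oxoglutarates and other β-keto esters with alkynoates to resorcinols, together with the Michael–Claisen route from ketones and acrylates to cyclohexane-1,3-diones. Ring B closes in a 6-(enolendo)-exo-trig acylation. No stereocentre survives: the quaternary C-4 of 13 and 14 is racemic and becomes sp2 on aromatisation. The step needs site selectivity in the donor (C-4 to C-5 and C-2 to C-1, not the reverse) and carbon rather than oxygen acylation: the ester group makes the methine the only site deprotonated by one equivalent of NaH, and the quaternary centre it leaves blocks tautomerisation to a 2-pyranone, so that O-acylation stays reversible while C-acylation is pulled through by the diketonate and finally by aromatisation. Conjugate addition is expected at the alkyne carbon β to the ester and not at C-4 of the chromene, which would give a cumulenolate.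

Step 9
Reactants: 15 5-[6,7-dimethoxy-8-(methoxymethoxy)-2H-chromen-3-yl]-2,4-dimethoxybenzene-1,3-diol
Product: 16 5-[(3S)-6,7-dimethoxy-8-(methoxymethoxy)-3,4-dihydro-2H-chromen-3-yl]-2,4-dimethoxybenzene-1,3-diol
Conditions: H2 (50 bar), [Ir(cod)(tBu-PHOX)][B(C6H3(CF3)2)4] (2 mol %; cod = 1,5-cyclooctadiene, tBu-PHOX = 4-tert-butyl-2-[2-(diphenylphosphino)phenyl]-4,5-dihydrooxazole), CH2Cl2, rt
Reagents that add atoms: none
Why: Asymmetric hydrogenation of the trisubstituted cyclic stilbene-type alkene of an isoflav-3-ene by a cationic iridium phosphine–oxazoline catalyst, a known route to isoflavans, in which the chiral ligand selects the alkene face and the antipode that gives the (3S) centre is used.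

Step 10
Reactants: 16 5-[(3S)-6,7-dimethoxy-8-(methoxymethoxy)-3,4-dihydro-2H-chromen-3-yl]-2,4-dimethoxybenzene-1,3-diol
Product: 17 3-hydroxy-2-methoxy-5-[(3S)-6,7-dimethoxy-8-(methoxymethoxy)-3,4-dihydro-2H-chromen-3-yl]cyclohexa-2,5-diene-1,4-dione
Conditions: PhI(OAc)2 (1.1 equiv), MeCN–H2O (3:1), 0 °C
Reagents that add atoms: water, O
Why: Oxidative demethylation of a para-methoxyphenol by PhI(OAc)2 (ligand exchange at the C-1 phenol, attack of water at the para carbon C-4, loss of methanol) should give the para-quinone and leave the C-3 hydroxyl as a vinylogous acid, while ring A, which has no free phenol, is not touched.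

Step 11
Reactants: 17 3-hydroxy-2-methoxy-5-[(3S)-6,7-dimethoxy-8-(methoxymethoxy)-3,4-dihydro-2H-chromen-3-yl]cyclohexa-2,5-diene-1,4-dione
Product: 18 5-[(3S)-8-hydroxy-6,7-dimethoxy-3,4-dihydro-2H-chromen-3-yl]-2,3-dimethoxycyclohexa-2,5-diene-1,4-dione
Conditions: HCl (1.25 M) in MeOH, 40 °C; then H2O
Reagents that add atoms: methanol, CO
Why: Acid-catalysed (Fischer-type) etherification of the vinylogous acid, under thermodynamic control that favours the 2,3-dimethoxy para-quinone, runs together with methanolysis of the MOM acetal and leaves the C-3 centre of the chroman untouched.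

**Compound list**

1 | 2-hydroxy-3,4-dimethoxybenzaldehyde | O=Cc1ccc(OC)c(OC)c1O | starting material
2 | 3,4-dimethoxy-2-(methoxymethoxy)benzaldehyde | O=Cc1ccc(OC)c(OC)c1OCOC | intermediate
3 | 3,4-dimethoxy-2-(methoxymethoxy)phenyl formate | O=COc1ccc(OC)c(OC)c1OCOC | intermediate
4 | 3,4-dimethoxy-2-(methoxymethoxy)phenol | Oc1ccc(OC)c(OC)c1OCOC | intermediate
5 | 2-hydroxy-4,5-dimethoxy-3-(methoxymethoxy)benzaldehyde | O=Cc1cc(OC)c(OC)c(OCOC)c1O | intermediate
6 | acrolein (prop-2-enal) | C=CC=O | starting material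
7 | 6,7-dimethoxy-8-(methoxymethoxy)-2H-chromene-3-carbaldehyde | O=CC1=Cc2cc(OC)c(OC)c(OCOC)c2OC1 | intermediate
8 | 3-(2,2-dibromoethenyl)-6,7-dimethoxy-8-(methoxymethoxy)-2H-chromene | BrC(Br)=CC1=Cc2cc(OC)c(OC)c(OCOC)c2OC1 | intermediate
9 | lithium [6,7-dimethoxy-8-(methoxymethoxy)-2H-chromen-3-yl]acetylide | [Li]C#CC1=Cc2cc(OC)c(OC)c(OCOC)c2OC1 | intermediate
10 | methyl 3-[6,7-dimethoxy-8-(methoxymethoxy)-2H-chromen-3-yl]prop-2-ynoate | COC(=O)C#CC1=Cc2cc(OC)c(OC)c(OCOC)c2OC1 | intermediate
11 | methyl methoxyacetate | COCC(=O)OC | starting material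
12 | methyl 2,4-dimethoxy-3-oxobutanoate (racemic) | COCC(=O)C(OC)C(=O)OC | intermediate
13 | dimethyl (2Z)-3-[6,7-dimethoxy-8-(methoxymethoxy)-2H-chromen-3-yl]-4-methoxy-4-(methoxyacetyl)pent-2-enedioate (racemic) | COCC(=O)C(OC)(C(=O)OC)/C(=C\C(=O)OC)C1=Cc2cc(OC)c(OC)c(OCOC)c2OC1 | intermediate
14 | methyl 2-[6,7-dimethoxy-8-(methoxymethoxy)-2H-chromen-3-yl]-6-hydroxy-1,5-dimethoxy-4-oxocyclohexa-2,5-diene-1-carboxylate (racemic, present as its sodium enolate) | COC(=O)C1(OC)C(O)=C(OC)C(=O)C=C1C1=Cc2cc(OC)c(OC)c(OCOC)c2OC1 | intermediate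
15 | 5-[6,7-dimethoxy-8-(methoxymethoxy)-2H-chromen-3-yl]-2,4-dimethoxybenzene-1,3-diol | COc1c(O)c(OC)c(O)cc1C1=Cc2cc(OC)c(OC)c(OCOC)c2OC1 | intermediate
16 | 5-[(3S)-6,7-dimethoxy-8-(methoxymethoxy)-3,4-dihydro-2H-chromen-3-yl]-2,4-dimethoxybenzene-1,3-diol | COc1c(O)c(OC)c(O)cc1[C@H]1COc2c(cc(OC)c(OC)c2OCOC)C1 | intermediate
17 | 3-hydroxy-2-methoxy-5-[(3S)-6,7-dimethoxy-8-(methoxymethoxy)-3,4-dihydro-2H-chromen-3-yl]cyclohexa-2,5-diene-1,4-dione | COC1=C(O)C(=O)C([C@H]2COc3c(cc(OC)c(OC)c3OCOC)C2)=CC1=O | intermediate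
18 | 5-[(3S)-8-hydroxy-6,7-dimethoxy-3,4-dihydro-2H-chromen-3-yl]-2,3-dimethoxycyclohexa-2,5-diene-1,4-dione | COC1=C(OC)C(=O)C([C@H]2COc3c(cc(OC)c(OC)c3O)C2)=CC1=O | target

**Count and risks**

Total step count: 11. Longest linear sequence: 10 (steps 1 to 6 and 8 to 11).

Steps most likely to fail:

Step 8. The Michael addition of the hindered tertiary enolate may be slow or revert. The Claisen closure may also be outrun by retro-Claisen fragmentation of the non-enolisable keto ester 13 or by reversible O-acylation, because the only enolate available is the weakly acidic methoxymethylene carbon. The fallback reverses the order of the two bond formations; it sets out from 10 and 12 and comes back at 15. The dianion of 12 (NaH, then n-BuLi, THF, −78 °C; 2 equiv) should be acylated at its methoxymethylene carbon by the ester of 10 to give methyl 7-[6,7-dimethoxy-8-(methoxymethoxy)-2H-chromen-3-yl]-2,4-dimethoxy-3,5-dioxohept-6-ynoate F1, so that the C-1–C-2 bond is made first. Mild base (Cs2CO3, MeCN) should then close the C-4–C-5 bond by intramolecular conjugate addition of the keto ester carbon to the ynone, giving 14, and the LiCl stage of step 8 should lead to 15.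

Step 9. The free phenols and the ortho methoxy group may inhibit the cationic catalyst or erode facial selectivity, and the acidic iridium hydrides may cleave the MOM acetal. The fallback sets the centre before ring B is built, on the benchmark substrate class of 2-substituted cinnamyl alcohols; it sets out from 7 and comes back at 16. Luche reduction of 7 (NaBH4, CeCl3·7H2O, MeOH, 0 °C) should give [6,7-dimethoxy-8-(methoxymethoxy)-2H-chromen-3-yl]methanol F2. Hydrogenation with the same iridium catalyst should give [(3S)-6,7-dimethoxy-8-(methoxymethoxy)-3,4-dihydro-2H-chromen-3-yl]methanol F3. Dess–Martin oxidation should give (3R)-6,7-dimethoxy-8-(methoxymethoxy)-3,4-dihydro-2H-chromene-3-carbaldehyde F4. Ohira–Bestmann homologation (dimethyl (1-diazo-2-oxopropyl)phosphonate, K2CO3, MeOH, 0 °C) should give (3S)-3-ethynyl-6,7-dimethoxy-8-(methoxymethoxy)-3,4-dihydro-2H-chromene F5. Treatment with n-BuLi and ClCO2Me should give methyl 3-[(3S)-6,7-dimethoxy-8-(methoxymethoxy)-3,4-dihydro-2H-chromen-3-yl]prop-2-ynoate F6. Under the conditions of step 8, with NaH held at one equivalent to spare the adjacent centre, F6 and 12 should pass through dimethyl (2Z)-3-[(3S)-6,7-dimethoxy-8-(methoxymethoxy)-3,4-dihydro-2H-chromen-3-yl]-4-methoxy-4-(methoxyacetyl)pent-2-enedioate F7 and methyl 2-[(3S)-6,7-dimethoxy-8-(methoxymethoxy)-3,4-dihydro-2H-chromen-3-yl]-6-hydroxy-1,5-dimethoxy-4-oxocyclohexa-2,5-diene-1-carboxylate F8 to 16.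

Step 10. Ligand exchange at the wrong phenol, or attack of water at C-2 instead of C-4, would lead to ortho-quinones, and the electron-rich ring may be over-oxidised. The fallback replaces the phenol-directed oxidation by oxidative demethylation of a para-dimethoxy pair; it sets out from 16 and comes back at 18. Exhaustive methylation (Me2SO4, K2CO3, acetone, reflux) should give (3S)-6,7-dimethoxy-8-(methoxymethoxy)-3-(2,3,4,5-tetramethoxyphenyl)-3,4-dihydro-2H-chromene F9. Oxidation with (NH4)2Ce(NO3)6 (MeCN–H2O, 0 °C) should give 5-[(3S)-6,7-dimethoxy-8-(methoxymethoxy)-3,4-dihydro-2H-chromen-3-yl]-2,3-dimethoxycyclohexa-2,5-diene-1,4-dione F10; competing oxidation of ring A is the open risk of this fallback. The acidic methanol of step 11 then removes the MOM group and gives 18.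

**Further compounds**

F1 | step 8 | methyl 7-[6,7-dimethoxy-8-(methoxymethoxy)-2H-chromen-3-yl]-2,4-dimethoxy-3,5-dioxohept-6-ynoate | COC(=O)C(OC)C(=O)C(OC)C(=O)C#CC1=Cc2cc(OC)c(OC)c(OCOC)c2OC1
F2 | step 9 | [6,7-dimethoxy-8-(methoxymethoxy)-2H-chromen-3-yl]methanol | OCC1=Cc2cc(OC)c(OC)c(OCOC)c2OC1
F3 | step 9 | [(3S)-6,7-dimethoxy-8-(methoxymethoxy)-3,4-dihydro-2H-chromen-3-yl]methanol | OC[C@H]1COc2c(cc(OC)c(OC)c2OCOC)C1
F4 | step 9 | (3R)-6,7-dimethoxy-8-(methoxymethoxy)-3,4-dihydro-2H-chromene-3-carbaldehyde | O=C[C@H]1COc2c(cc(OC)c(OC)c2OCOC)C1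
F5 | step 9 | (3S)-3-ethynyl-6,7-dimethoxy-8-(methoxymethoxy)-3,4-dihydro-2H-chromene | C#C[C@H]1COc2c(cc(OC)c(OC)c2OCOC)C1
F6 | step 9 | methyl 3-[(3S)-6,7-dimethoxy-8-(methoxymethoxy)-3,4-dihydro-2H-chromen-3-yl]prop-2-ynoate | COC(=O)C#C[C@H]1COc2c(cc(OC)c(OC)c2OCOC)C1
F7 | step 9 | dimethyl (2Z)-3-[(3S)-6,7-dimethoxy-8-(methoxymethoxy)-3,4-dihydro-2H-chromen-3-yl]-4-methoxy-4-(methoxyacetyl)pent-2-enedioate (both epimers at C-4) | COCC(=O)C(OC)(C(=O)OC)/C(=C\C(=O)OC)[C@H]1COc2c(cc(OC)c(OC)c2OCOC)C1
F8 | step 9 | methyl 2-[(3S)-6,7-dimethoxy-8-(methoxymethoxy)-3,4-dihydro-2H-chromen-3-yl]-6-hydroxy-1,5-dimethoxy-4-oxocyclohexa-2,5-diene-1-carboxylate (both epimers at C-1) | COC(=O)C1(OC)C(O)=C(OC)C(=O)C=C1[C@H]1COc2c(cc(OC)c(OC)c2OCOC)C1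
F9 | step 10 | (3S)-6,7-dimethoxy-8-(methoxymethoxy)-3-(2,3,4,5-tetramethoxyphenyl)-3,4-dihydro-2H-chromene | COc1cc([C@H]2COc3c(cc(OC)c(OC)c3OCOC)C2)c(OC)c(OC)c1OC
F10 | step 10 | 5-[(3S)-6,7-dimethoxy-8-(methoxymethoxy)-3,4-dihydro-2H-chromen-3-yl]-2,3-dimethoxycyclohexa-2,5-diene-1,4-dione | COC1=C(OC)C(=O)C([C@H]2COc3c(cc(OC)c(OC)c3OCOC)C2)=CC1=O
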